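The tridepside is cut at ring B itself: ring A and ring C arrive as orsellinate units, but ring B is grown from an open chain already esterified to O-4 of ring C. Ring B is a resorcinol whose oxygens differ, O-2 being a free ester-chelated hydroxyl and O-4 the point of attachment of ring A; a photochemical vinylketene–ynol ether benzannulation exploits exactly this. In one operation it forms C5–C6, C2–C3, C4–C5 and C1–C2, closes ring B, and delivers C2–OH free and C4–O silylated next to the hindered C1 ester. Its precursor is the (E)-5-diazo-3-methyl-4-oxopent-2-enoate of methyl orsellinate, combined with (triisopropylsilyloxy)acetylene.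

Key step: step 6

Remark: the ring C 2-hydroxyl is carried free throughout (it is hydrogen-bonded to the methyl ester, inert to the acylations used, and of the same kind as the phenol the key step creates on ring B), and the diazo group is installed before the aryl ester is made, so that no strong base meets a depside-type ester.

Step 1
Reactants: 1 butane-2,3-dione; 2 methyl (triphenylphosphoranylidene)acetate
Product: 3 methyl (2E)-3-methyl-4-oxopent-2-enoate
Conditions: 1 (2 equiv), CH2Cl2, 0 °C to rt
Reagents that add atoms: none
Why: Wittig olefination with a stabilised ylide, in which the dione is used in excess to prevent double olefination and the reversible addition of the stabilised ylide should place the acetyl group trans to the ester (E alkene).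

Step 2
Reactants: 3 methyl (2E)-3-methyl-4-oxopent-2-enoate
Product: 5 methyl (2E)-5-diazo-3-methyl-4-oxopent-2-enoate, via trifluoroacetyl diketone 4 (not isolated)
Conditions: LiN(SiMe3)2, THF, –78 °C (ketone added to base); CF3CO2CH2CF3, –78 °C; then MeSO2N3, Et3N, H2O (1 equiv), MeCN, rt
Reagents that add atoms: methanesulfonyl azide CS(=O)(=O)N=[N+]=[N-]
Why: Danheiser detrifluoroacetylative diazo transfer, in which kinetic deprotonation of the methyl ketone and Claisen trifluoroacetylation give the activated diketone 4, to which the sulfonyl azide transfers N2 with loss of the trifluoroacetyl group, the only ester present at this stage being a simple methyl ester.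

Step 3
Reactants: 5 methyl (2E)-5-diazo-3-methyl-4-oxopent-2-enoate
Product: 6 (2E)-5-diazo-3-methyl-4-oxopent-2-enoic acid
Conditions: LiOH, THF/H2O, 0 °C; then cold aq. citric acid to pH 4, EtOAc extraction, used at once
Reagents that add atoms: lithium hydroxide [Li+].[OH-]
Why: Saponification of an unhindered conjugated methyl ester at 0 °C, which the base-stable α-diazoketone should survive, the acid being set free only by a weak acid in the cold.

Step 4
Reactants: 6 (2E)-5-diazo-3-methyl-4-oxopent-2-enoic acid; 7 methyl orsellinate (methyl 2,4-dihydroxy-6-methylbenzoate)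
Product: 8 methyl 4-{[(2E)-5-diazo-3-methyl-4-oxopent-2-enoyl]oxy}-2-hydroxy-6-methylbenzoate
Conditions: DCC, DMAP (cat.), CH2Cl2, 0 °C to rt, dark
Reagents that add atoms: none
Why: Steglich esterification under neutral conditions that spare the diazoketone, in which only the non-chelated 4-OH of 7 should be acylated because the 2-OH is hydrogen-bonded to the neighbouring ester carbonyl.

Step 5
Reactants: 9 tert-butyl formate; 10 dibromomethane
Product: 13 (triisopropylsilyloxy)acetylene, via dibromomethyllithium 11 (not isolated), via lithium ethynolate 12 (not isolated)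
Conditions: 10, lithium 2,2,6,6-tetramethylpiperidide, THF, –78 °C; 9; LiN(SiMe3)2, then n-BuLi, –78 to 0 °C; i-Pr3SiCl, –78 to 0 °C; distillation
Reagents that add atoms: chlorotriisopropylsilane CC(C)[Si](Cl)(C(C)C)C(C)C
Why: Kowalski ynolate synthesis followed by O-silylation, in which 11 adds to the formate, base-induced loss of tert-butoxide and bromine–lithium exchange give a carbenoid that rearranges by a 1,2-hydride shift (Fritsch–Buttenberg–Wiechell type) to ynolate 12, and the bulky silyl chloride should trap 12 on oxygen while leaving the hindered tert-butoxide alone.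

Step 6
Reactants: 8 methyl 4-{[(2E)-5-diazo-3-methyl-4-oxopent-2-enoyl]oxy}-2-hydroxy-6-methylbenzoate; 13 (triisopropylsilyloxy)acetylene
Product: 18 methyl 2-hydroxy-4-{[2-hydroxy-6-methyl-4-(triisopropylsilyloxy)benzoyl]oxy}-6-methylbenzoate, via vinylketene 14 (not isolated), via siloxycyclobutenone 15 (not isolated), via dienylketene 16 (not isolated), via cyclohexadienone 17 (not isolated)
Conditions: 13 (2.5 equiv), degassed ClCH2CH2Cl (0.02 M), hν (365 nm), 20 °C; then 80 °C
Reagents that add atoms: none
Why: Light expels N2 from 8 and Wolff rearrangement shifts the alkenyl group to the former diazo carbon (C5–C6) to give vinylketene 14. The nucleophilic CH carbon of ynol ether 13 attacks the ketene carbonyl carbon in a (2+2) cycloaddition (C2–C3 and C4–C5) to give cyclobutenone 15, which opens in a 4-electron electrocyclic reaction to dienylketene 16. Ring B is closed by thermal disrotatory 6-electron electrocyclisation of 16 (C1–C2), and the dienone 17, a transient racemate, enolises to the phenol, so that no stereocentre remains. The closest known reaction is the second-generation Danheiser benzannulation of α'-diazo enones with siloxyalkynes, which gives resorcinol monosilyl ethers. The required regiochemistry (silyloxy at C4, free OH at C2) follows from the polarisation of the ynol ether, and the E alkene of 8 keeps the aryloxycarbonyl group on the outside of the closing triene and away from the ketene, which a Z isomer could capture as a pyranone. Light of 365 nm should be absorbed by the diazoketone alone, which avoids photo-Fries cleavage and E/Z isomerisation of the aryl enoate, and high dilution with excess 13 should let the cycloaddition outrun capture of the ketene by the chelated phenols.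

Step 7
Reactants: 18 methyl 2-hydroxy-4-{[2-hydroxy-6-methyl-4-(triisopropylsilyloxy)benzoyl]oxy}-6-methylbenzoate
Product: 19 methyl 4-[(2,4-dihydroxy-6-methylbenzoyl)oxy]-2-hydroxy-6-methylbenzoate (methyl lecanorate)
Conditions: Bu4NF, AcOH, THF, 0 °C
Reagents that add atoms: none
Why: Fluoride-mediated cleavage of an aryl silyl ether, buffered with acetic acid so that the phenoxide is protonated before it can attack the depside ester.

Step 8
Reactants: 7 methyl orsellinate
Product: 20 methyl 2,4-bis(benzyloxy)-6-methylbenzoate
Conditions: BnBr (2.5 equiv), K2CO3, DMF, 60 °C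
Reagents that add atoms: benzyl bromide BrCc1ccccc1
Why: Williamson ether synthesis, in which excess benzyl bromide in warm DMF should alkylate both phenols, the chelated 2-OH reacting last.

Step 9
Reactants: 20 methyl 2,4-bis(benzyloxy)-6-methylbenzoate
Product: 21 2,4-bis(benzyloxy)-6-methylbenzoic acid
Conditions: KOH, DMSO/H2O, 90 °C; then aq. HCl
Reagents that add atoms: potassium hydroxide [K+].[OH-]
Why: Saponification of a di-ortho-substituted benzoate by poorly solvated hydroxide in hot aqueous DMSO, conditions to which benzyl ethers are inert.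

Step 10
Reactants: 21 2,4-bis(benzyloxy)-6-methylbenzoic acid; 19 methyl 4-[(2,4-dihydroxy-6-methylbenzoyl)oxy]-2-hydroxy-6-methylbenzoate
Product: 23 methyl 4-[(4-{[2,4-bis(benzyloxy)-6-methylbenzoyl]oxy}-2-hydroxy-6-methylbenzoyl)oxy]-2-hydroxy-6-methylbenzoate, via acid chloride 22 (not isolated)
Conditions: (COCl)2, DMF (cat.), CH2Cl2, 0 °C to rt, evaporate; then 19, Et3N, DMAP (cat.), CH2Cl2, 0 °C
Reagents that add atoms: none
Why: Acid chloride formation and nucleophilic acyl substitution (classical depside esterification), in which only the ring B 4-OH of 19 should react because the two other phenols are hydrogen-bonded to ortho ester carbonyls.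

Step 11
Reactants: 23 methyl 4-[(4-{[2,4-bis(benzyloxy)-6-methylbenzoyl]oxy}-2-hydroxy-6-methylbenzoyl)oxy]-2-hydroxy-6-methylbenzoate
Product: 24 methyl 4-({4-[(2,4-dihydroxy-6-methylbenzoyl)oxy]-2-hydroxy-6-methylbenzoyl}oxy)-2-hydroxy-6-methylbenzoate (CNP0212402.0)
Conditions: H2 (1 atm), 10% Pd/C, EtOAc, rt
Reagents that add atoms: none
Why: Catalytic hydrogenolysis of the two benzyl aryl ethers over palladium on carbon, which should leave the aryl esters and the methyl ester untouched.

Compound list
1 | butane-2,3-dione | CC(=O)C(C)=O | starting material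
2 | methyl (triphenylphosphoranylidene)acetate | COC(=O)C=P(c1ccccc1)(c1ccccc1)c1ccccc1 | starting material
3 | methyl (2E)-3-methyl-4-oxopent-2-enoate | C/C(=C\C(=O)OC)C(C)=O | intermediate
4 | methyl (2E)-7,7,7-trifluoro-3-methyl-4,6-dioxohept-2-enoate (trifluoroacetyl diketone) | C/C(=C\C(=O)OC)C(=O)CC(=O)C(F)(F)F | intermediate (not isolated)
5 | methyl (2E)-5-diazo-3-methyl-4-oxopent-2-enoate | C/C(=C\C(=O)OC)C(=O)C=[N+]=[N-] | intermediate
6 | (2E)-5-diazo-3-methyl-4-oxopent-2-enoic acid | C/C(=C\C(=O)O)C(=O)C=[N+]=[N-] | intermediate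
7 | methyl orsellinate (methyl 2,4-dihydroxy-6-methylbenzoate) | COC(=O)c1c(C)cc(O)cc1O | starting material
8 | methyl 4-{[(2E)-5-diazo-3-methyl-4-oxopent-2-enoyl]oxy}-2-hydroxy-6-methylbenzoate | C/C(=C\C(=O)Oc1cc(C)c(C(=O)OC)c(O)c1)C(=O)C=[N+]=[N-] | intermediate
9 | tert-butyl formate | CC(C)(C)OC=O | starting material
10 | dibromomethane | BrCBr | starting material
11 | dibromomethyllithium | [Li]C(Br)Br | intermediate (not isolated)
12 | lithium ethynolate | [Li+].[O-]C#C | intermediate (not isolated)
13 | (triisopropylsilyloxy)acetylene | C#CO[Si](C(C)C)(C(C)C)C(C)C | intermediate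
14 | methyl 2-hydroxy-6-methyl-4-{[(2E)-3-methyl-5-oxopenta-2,4-dienoyl]oxy}benzoate (vinylketene) | C/C(=C\C(=O)Oc1cc(C)c(C(=O)OC)c(O)c1)C=C=O | intermediate (not isolated)
15 | methyl 2-hydroxy-6-methyl-4-({(2E)-3-[2-oxo-4-(triisopropylsilyloxy)cyclobut-3-en-1-yl]but-2-enoyl}oxy)benzoate (siloxycyclobutenone, racemic) | C/C(=C\C(=O)Oc1cc(C)c(C(=O)OC)c(O)c1)C1C(=O)C=C1O[Si](C(C)C)(C(C)C)C(C)C | intermediate (not isolated)
16 | methyl 2-hydroxy-6-methyl-4-{[(2E,4E)-3-methyl-7-oxo-5-(triisopropylsilyloxy)hepta-2,4,6-trienoyl]oxy}benzoate (dienylketene) | C/C(=C\C(=O)Oc1cc(C)c(C(=O)OC)c(O)c1)/C=C(\C=C=O)O[Si](C(C)C)(C(C)C)C(C)C | intermediate (not isolated)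
17 | 3-hydroxy-4-(methoxycarbonyl)-5-methylphenyl 2-methyl-6-oxo-4-(triisopropylsilyloxy)cyclohexa-2,4-diene-1-carboxylate (cyclohexadienone, racemic) | O=C1C=C(O[Si](C(C)C)(C(C)C)C(C)C)C=C(C)C1C(=O)Oc1cc(C)c(C(=O)OC)c(O)c1 | intermediate (not isolated)
18 | methyl 2-hydroxy-4-{[2-hydroxy-6-methyl-4-(triisopropylsilyloxy)benzoyl]oxy}-6-methylbenzoate | COC(=O)c1c(C)cc(OC(=O)c2c(C)cc(O[Si](C(C)C)(C(C)C)C(C)C)cc2O)cc1O | intermediate
19 | methyl 4-[(2,4-dihydroxy-6-methylbenzoyl)oxy]-2-hydroxy-6-methylbenzoate (methyl lecanorate) | COC(=O)c1c(C)cc(OC(=O)c2c(C)cc(O)cc2O)cc1O | intermediate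
20 | methyl 2,4-bis(benzyloxy)-6-methylbenzoate | COC(=O)c1c(C)cc(OCc2ccccc2)cc1OCc1ccccc1 | intermediate
21 | 2,4-bis(benzyloxy)-6-methylbenzoic acid | OC(=O)c1c(C)cc(OCc2ccccc2)cc1OCc1ccccc1 | intermediate
22 | 2,4-bis(benzyloxy)-6-methylbenzoyl chloride | ClC(=O)c1c(C)cc(OCc2ccccc2)cc1OCc1ccccc1 | intermediate (not isolated)
23 | methyl 4-[(4-{[2,4-bis(benzyloxy)-6-methylbenzoyl]oxy}-2-hydroxy-6-methylbenzoyl)oxy]-2-hydroxy-6-methylbenzoate | COC(=O)c1c(C)cc(OC(=O)c2c(C)cc(OC(=O)c3c(C)cc(OCc4ccccc4)cc3OCc3ccccc3)cc2O)cc1O | intermediate
24 | methyl 4-({4-[(2,4-dihydroxy-6-methylbenzoyl)oxy]-2-hydroxy-6-methylbenzoyl}oxy)-2-hydroxy-6-methylbenzoate (CNP0212402.0) | COC(=O)c1c(C)cc(OC(=O)c2c(C)cc(OC(=O)c3c(C)cc(O)cc3O)cc2O)cc1O | target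

Total step count: 11.
Longest linear sequence: 8 steps (steps 1, 2, 3, 4, 6, 7, 10, 11).

Steps most likely to fail

Step 6. The enoate may isomerise to the Z form under irradiation, or the vinylketene may be captured by a phenolic hydroxyl, so that the ketene is diverted before ring B closes. The fallback gives up the benzannulation for a classical depside coupling; it sets out from 7 and 21 and comes back to the route at 19. Acid 21 is converted into acid chloride 22 as in step 10 and used to acylate the 4-OH of 7 (Et3N, DMAP (cat.), CH2Cl2, 0 °C), which should give methyl 4-{[2,4-bis(benzyloxy)-6-methylbenzoyl]oxy}-2-hydroxy-6-methylbenzoate F1. Hydrogenolysis of F1 (H2, 10% Pd/C, EtOAc) should then give 19, after which steps 10 and 11 follow unchanged.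

Step 5. The dibromo adduct of the formate may follow bromine–lithium exchange paths that end in a vinyl anion and not in the carbenoid, so that little ynolate is formed. The fallback makes the C–O bond by oxygen transfer and not by rearrangement; it sets out from acetylene, bought in place of 9 and 10, and comes back to the route at 12. Acetylene is deprotonated with n-BuLi in THF at –78 °C to lithium acetylide F2. F2 is oxidised by lithium tert-butyl peroxide (from tert-butyl hydroperoxide and LiN(SiMe3)2, –78 to –20 °C) to ynolate 12, which is trapped on oxygen with i-Pr3SiOSO2CF3 at –78 °C to give 13.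

Step 2. Deprotonation may occur at the allylic C3-methyl group, or the enolate may add to the 4-oxoenoate of a second molecule, so that oligomers form in place of diketone 4. The fallback avoids a free enolate; it sets out from 3 and comes back to the route at 5. Soft enolisation of 3 (Me3SiOSO2CF3, Et3N, CH2Cl2, 0 °C) should give methyl (2E)-3-methyl-4-(trimethylsilyloxy)penta-2,4-dienoate F3. Bromination of F3 with N-bromosuccinimide (THF, –78 to 0 °C) should give methyl (2E)-5-bromo-3-methyl-4-oxopent-2-enoate F4. Treatment of F4 with N,N'-ditosylhydrazine and DBU (THF, 0 °C) displaces bromide and eliminates two sulfinates, which should give 5.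

Further compounds
F1 | step 6 | methyl 4-{[2,4-bis(benzyloxy)-6-methylbenzoyl]oxy}-2-hydroxy-6-methylbenzoate | COC(=O)c1c(C)cc(OC(=O)c2c(C)cc(OCc3ccccc3)cc2OCc2ccccc2)cc1O
F2 | step 5 | lithium acetylide | [Li]C#C
F3 | step 2 | methyl (2E)-3-methyl-4-(trimethylsilyloxy)penta-2,4-dienoate | C/C(=C\C(=O)OC)C(=C)O[Si](C)(C)C
F4 | step 2 | methyl (2E)-5-bromo-3-methyl-4-oxopent-2-enoate | C/C(=C\C(=O)OC)C(=O)CBr
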